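## The problem

The target 25 is a cyclohexa-1,4-diene. C1 carries the 2-acetoxypentadecyl chain, C3 a free hydroxyl, C5 a methoxy group as a methyl enol ether and C6 an acetate; the chain has a second acetate at C2'. No other ring is fused to it, so the task is to build one six-membered carbocycle with two isolated double bonds (C1=C2, C4=C5) and two doubly allylic carbinol carbons (C3, C6) without ever letting it aromatise. Three stereocentres are needed: C3 (R) and C6 (S) stand cis but 1,4 to each other across a nearly flat ring and cannot control one another there, and C2' (R) is insulated from the ring by a methylene group. Each must therefore come from its own reagent-controlled event or from the chiral pool, before the ring is closed. The fragile elements are the enol ether (hydrolysis), the two doubly allylic C–O bonds (ionisation, then loss of water, methanol or acetic acid gives an arene), the skipped diene (base-induced conjugation) and the acetates (cleavage or migration under basic fluoride). A ring ketone at C5 has to be avoided, since its enol opens the way to a phenol. O3 must stay distinguishable from O6 and O2' to the end. What makes a short ring closure possible is that C5 with its methoxy group and the carbinol C6 are together a methyl α-hydroxy ester at the oxidation level of the target, while C4 can be brought in as the terminal carbon of a vinyl group on C3. A Z-configured C1=C2 bond then holds C5 and C4 within reach, so one carbonyl–olefin ring closure makes C4=C5 and the enol ether together.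

## Retrosynthesis

**Protecting groups (25 ⇒ 24 ⇒ 23 ⇒ 22).** The last bonds cut are the two O–acetyl bonds and O3–H, which goes back to an O3–Si bond. Acetates cannot be present earlier, because an alkylidenating titanium reagent would not tell them from the C5 ester. All three oxygens therefore enter the ring closure as silyl ethers: the robust tert-butyldiphenylsilyl (TBDPS) group on O3 and triethylsilyl (TES) groups on O6 and O2' (22). The forward steps must remove the two TES groups beside the TBDPS ether without hydrolysing the enol ether (23), acetylate (24), and free O3 with buffered fluoride without moving an acetate.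

**Ring (22 ⇒ 21).** The C4=C5 double bond is cut back to the ester carbonyl at C5 and a vinyl group on C3. Unlike a C1–C6 or C5–C6 cut, this creates no stereocentre in the ring closure. Unlike a diene metathesis across C4=C5, it needs no separately made enol ether, because the methoxy group is the ester's own. Precursor 21 is acyclic, already holds all three stereocentres, and stores C5 as an ordinary ester. The forward step must close the ring faster than it merely alkylidenates the ester and must leave the trisubstituted alkene and the silyl ethers alone.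

**C6 (21 ⇒ 20 ⇒ 19).** The O6–Si bond and then the C6–H bond are cut, giving α-keto ester 19. A ketone at C6 is the direct product of acylating a C1 nucleophile with an oxalate. Adding the same nucleophile to a glyoxylate would give both C6 epimers. The forward reduction must be reagent-controlled, since C3 and C2' are too remote to help, and must be 1,2-selective.

**C1–C6 (19 ⇒ 16 + 17).** The C1–C6 bond is cut to alkenyl iodide 16, used as alkenyllithium 18, and dimethyl oxalate 17, which supplies C5, C6 and the methoxy group. C5 and C6 are deliberately brought in after the C1–C1' bond. If the ester were present earlier, the organometallic chemistry at C1 would have to tolerate it, and an O2' alkoxide would close a six-membered lactone onto C5 with loss of the methoxy group. In 16, O2' is already capped.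

**Alkene geometry (16 ⇒ 15 ⇒ 14 ⇒ 13).** The C1–I bond goes back to a C1–Sn bond, and the C1–Sn and C2–H bonds to alkyne 13. Anti addition of H and Sn puts tin, and later C6, cis to C3, as the ring closure requires. The other possible alkyne (C6–C1≡C2–C3) would need a syn hydrometallation with regiocontrol between two similar propargylic carbinol carbons, followed by an alkenylcopper/epoxide union next to an ester. Here the free O2'–H of 13 directs tin to C1, and the bulky TBDPS ether on C3 works in the same direction.

**C1–C1' (13 ⇒ 7 + 11).** The sp–sp3 bond is cut to lithium acetylide 12, made from terminal alkyne 7, and terminal epoxide 11. Both fragments are small, neither stereocentre is touched, and the forward reaction only has to open the epoxide at its unsubstituted carbon.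

**C3 (7 ⇒ 6 ⇒ 5 ⇒ 4 ⇒ 1 + 2).** The C(sp)–H bond goes back to a C–SiMe3 bond, the O3–Si bond to the free carbinol 5, and 5 to racemate 4, made from acetylide 3 (from 1) and acrolein 2 by forming C2–C3. The trimethylsilyl group is kept through the resolution on purpose. It makes the alkynyl arm clearly larger than the vinyl arm, which is what a lipase needs to distinguish the enantiomers.

**C2' (11 ⇒ 10 ⇒ 8 + 9).** The epoxide is cut back to chlorohydrin 10 and, at the C3'–C4' bond, to dodecylmagnesium bromide 8 and (R)-epichlorohydrin 9. The stereocentre is bought, and no bond to it is made or broken.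

## Roads not taken

**Alternative 1:** The ring is cut at C1–C6 and C2–C3. The precursor is dienyne A1, in which an alkyne C1≡C2 and a trioxygenated diene C3=C4–C5=C6 are linked by a diisopropylsilylene bridge between O6 and O2'. Heating in toluene, or [Rh(cod)Cl]2 with AgSbF6 (univalent rhodium), would close the carbocycle and a seven-membered silaketal in one [4+2] event to give A2.
- Merits: two C–C bonds and both ring stereocentres arise in one step. C2' relays its configuration to C6 and C3 through the tether, so epichlorohydrin would be the only chiral input. Cleaving the silylene frees exactly O6 and O2' for acetylation while O3 stays silylated.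
- Weak points: an unactivated alkyl alkyne and a very electron-rich diene are electronically mismatched. The 1-silyloxy-2-methoxy-4-silyloxybutadiene must be made with defined geometry and is labile to hydrolysis. Facial control must pass from C2' through a seven-membered tether. The product is a cyclohexadiene that can lose silanol on prolonged heating.
- Comparison: in bonds per step and in stereochemical economy this road is better. The chosen plan offers C–C bond formations of broad scope (acetylide/epoxide, alkenyllithium/oxalate), stereocentres set one at a time by independent methods, and a ring closure that starts from a stable ester.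

**Alternative 2:** The ring is cut at C5–C6 and C3–C4. The (1E,3E)-diene A3 (silyloxy at C6, acetoxy at C3) would add thermally to the exocyclic alkene of the lactic-acid-derived dioxolanone A4 to give spiro adduct A5, with C5 as a quaternary centre carrying a masked α-hydroxy acid.
- Merits: the ring and the cis relation of O3 and O6 are made in one intermolecular step. The tert-butyl acetal of A4 selects the face, and the silyloxy terminus fixes the regiochemistry. As long as the carboxyl sits on C5, no aromatisation is possible.
- Weak points: C4 is a methylene after the cycloaddition. C5 must be unveiled by acetal hydrolysis and oxidative decarboxylation as a ketone and then turned regioselectively into the C4=C5 methyl enol ether. That ketone is β to the C3 acetate, so it is the enolisable intermediate most likely to eliminate towards a phenol. The oxygen pattern of A5 (acetate on O3, silyl on O6 and O2') is the inverse of the target's and must be exchanged.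
- Comparison: the cycloaddition itself is better than anything in the chosen route at setting C3 and C6 together. The chosen plan takes C5 from dimethyl oxalate at the correct oxidation level and never passes a ring ketone.

**Alternative 3:** Only C1–C6 is cut. Iodo aldehyde A6 would close under CrCl2 with catalytic NiCl2 (divalent chromium, divalent nickel) and a chiral oxazoline–sulfonamide ligand to give A7.
- Merits: the conditions are neutral and highly chemoselective. Ring closures of alkenyl iodides onto aldehydes have a broader record for carbocycles than titanium-mediated ester–olefin closure, which is a real advantage in precedent. A7 has O6 free and O3 and O2' already differentiated, so the endgame is shorter.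
- Weak points: C6 is created in the ring closure, where 1,4-induction from C3 is weak and everything rests on the ligand. A6 carries the C4=C5 enol ether as an α-methoxy enal with a γ-silyloxy stereocentre; this unit is prone to γ-enolisation and double-bond isomerisation, and it cyclises only in one geometry. Chromium is used in stoichiometric amount.
- Comparison: equal or shorter in steps. The chosen plan sets C6 on an acyclic α-keto ester, where a wrong outcome can be corrected by inversion, forms no stereocentre during ring closure, and makes the enol ether only in the ring-forming step.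

Key step: step 14

Remarks on the chemistry (assumptions):
- In the lipase acylation of 4 the trimethylsilylethynyl group is taken as the large and the vinyl group as the medium substituent, so the (R)-alcohol is expected to be acylated and the (S)-alcohol 5 recovered.
- In the oxazaborolidine reduction of 19 the branched alkenyl group is taken as the large and the methoxycarbonyl group as the small substituent, as for α-substituted enones; the catalyst enantiomer that furnishes 20 is the one used.

## Route

Step 1
Reactants: 1 (trimethylsilyl)acetylene; 2 acrolein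
Product: 4 rac-5-(trimethylsilyl)pent-1-en-4-yn-3-ol, via lithium (trimethylsilyl)acetylide 3 (not isolated)
Conditions: n-BuLi, THF, −78 °C; then 2, −78 °C; aq. NH4Cl
Reagents that add atoms: none
Why: Addition of a lithium acetylide to an aldehyde; at −78 °C the acetylide adds 1,2 to acrolein and forms the C2–C3 bond, giving the C3 carbinol as the racemate that is resolved in step 2.

Step 2
Reactants: 4 rac-5-(trimethylsilyl)pent-1-en-4-yn-3-ol
Product: 5 (3S)-5-(trimethylsilyl)pent-1-en-4-yn-3-ol
Conditions: Candida antarctica lipase B (immobilised), vinyl acetate, MTBE, 30 °C, run to slightly beyond half conversion; chromatography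
Reagents that add atoms: none
Why: Lipase-catalysed kinetic resolution by irreversible acylation; with the silylalkynyl arm as the large and vinyl as the medium group the (R)-alcohol should be acetylated, and the unreacted (S)-alcohol, which has the C3 configuration of the target, is recovered.

Step 3
Reactants: 5 (3S)-5-(trimethylsilyl)pent-1-en-4-yn-3-ol
Product: 6 tert-butyl(diphenyl){[(3S)-5-(trimethylsilyl)pent-1-en-4-yn-3-yl]oxy}silane
Conditions: TBDPSCl, imidazole, DMF, rt
Reagents that add atoms: tert-butyl(chloro)diphenylsilane, CC(C)(C)[Si](Cl)(c1ccccc1)c1ccccc1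
Why: Standard silylation of a secondary alcohol; the TBDPS group marks O3 and is the one silyl ether meant to survive until the last step.

Step 4
Reactants: 6 tert-butyl(diphenyl){[(3S)-5-(trimethylsilyl)pent-1-en-4-yn-3-yl]oxy}silane
Product: 7 tert-butyl[(3S)-pent-1-en-4-yn-3-yloxy]diphenylsilane
Conditions: K2CO3, MeOH, rt
Reagents that add atoms: none
Why: Base-catalysed methanolysis of the C(sp)–Si bond; the hindered O–Si bond of the TBDPS ether is not attacked under these conditions.

Step 5
Reactants: 8 dodecylmagnesium bromide; 9 (R)-epichlorohydrin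
Product: 10 (2R)-1-chloropentadecan-2-ol
Conditions: CuI (cat.), THF, −40 → 0 °C; aq. NH4Cl
Reagents that add atoms: none
Why: Copper-catalysed Grignard opening of the epoxide at its unsubstituted carbon, which is faster than displacement of chloride; no bond to the stereocentre is touched, and it becomes C2'.

Step 6
Reactants: 10 (2R)-1-chloropentadecan-2-ol
Product: 11 (2R)-2-tridecyloxirane
Conditions: NaOH, H2O/Et2O, rt
Reagents that add atoms: none
Why: Intramolecular Williamson ether closure of the chlorohydrin; the C–O bond at the stereocentre is retained, so the (R)-epoxide results.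

Step 7
Reactants: 7 tert-butyl[(3S)-pent-1-en-4-yn-3-yloxy]diphenylsilane; 11 (2R)-2-tridecyloxirane
Product: 13 (3S,7R)-3-[(tert-butyldiphenylsilyl)oxy]icos-1-en-4-yn-7-ol, via lithium acetylide of the silyl ether 12 (not isolated)
Conditions: n-BuLi, THF, −78 °C; BF3·OEt2, then 11, −78 °C; aq. NH4Cl
Reagents that add atoms: none
Why: BF3-assisted opening of a terminal epoxide by a lithium acetylide (Yamaguchi–Hirao alkynylation) at the unsubstituted carbon; it forms C1–C1', leaves C3 and C2' untouched, and delivers O2' as the free hydroxyl needed in step 8.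

Step 8
Reactants: 13 (3S,7R)-3-[(tert-butyldiphenylsilyl)oxy]icos-1-en-4-yn-7-ol
Product: 14 (3S,4Z,7R)-3-[(tert-butyldiphenylsilyl)oxy]-5-(tributylstannyl)icosa-1,4-dien-7-ol
Conditions: [Cp*RuCl]4 (cat.), Bu3SnH, CH2Cl2, rt, dark
Reagents that add atoms: tributyltin hydride, CCCC[SnH](CCCC)CCCC
Why: Ruthenium-catalysed trans-hydrostannation of an internal alkyne; hydrogen bonding of the free homopropargylic hydroxyl to the chloride ligand should steer tin to the proximal carbon C1, and the bulky silyloxy-bearing C3 disfavours the other regioisomer. The anti addition puts tin cis to C3, the geometry the ring closure needs, and the terminal alkene is not touched.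

Step 9
Reactants: 14 (3S,4Z,7R)-3-[(tert-butyldiphenylsilyl)oxy]-5-(tributylstannyl)icosa-1,4-dien-7-ol
Product: 15 tert-butyl{[(3S,4Z,7R)-7-[(triethylsilyl)oxy]-5-(tributylstannyl)icosa-1,4-dien-3-yl]oxy}diphenylsilane
Conditions: TESCl, imidazole, CH2Cl2, 0 °C → rt
Reagents that add atoms: chlorotriethylsilane, CC[Si](Cl)(CC)CC
Why: Standard silylation; O2' must be capped before the C5 ester arrives, because a free O2' would close a six-membered lactone onto it.

Step 10
Reactants: 15 tert-butyl{[(3S,4Z,7R)-7-[(triethylsilyl)oxy]-5-(tributylstannyl)icosa-1,4-dien-3-yl]oxy}diphenylsilane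
Product: 16 tert-butyl{[(3S,4Z,7R)-5-iodo-7-[(triethylsilyl)oxy]icosa-1,4-dien-3-yl]oxy}diphenylsilane
Conditions: I2, CH2Cl2, 0 °C
Reagents that add atoms: iodine, II
Why: Iododestannylation, an ipso substitution at the sp2 carbon that proceeds with retention of alkene geometry and is much faster than addition of iodine to the other alkenes.

Step 11
Reactants: 16 tert-butyl{[(3S,4Z,7R)-5-iodo-7-[(triethylsilyl)oxy]icosa-1,4-dien-3-yl]oxy}diphenylsilane; 17 dimethyl oxalate
Product: 19 methyl (3Z,5S)-5-[(tert-butyldiphenylsilyl)oxy]-2-oxo-3-[(2R)-2-[(triethylsilyl)oxy]pentadecyl]hepta-3,6-dienoate, via alkenyllithium 18 (not isolated)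
Conditions: t-BuLi (2 equiv.), Et2O, −78 °C; cannulation into 17 (excess) in THF, −78 °C; aq. NH4Cl
Reagents that add atoms: none
Why: Iodine–lithium exchange with retention, then acylation of the alkenyllithium by excess dialkyl oxalate, whose tetrahedral adduct is stable at low temperature so that one addition gives the α-keto ester. Ether solvent and −78 °C are chosen to suppress 1,4-migration of silicon from oxygen to carbon.

Step 12
Reactants: 19 methyl (3Z,5S)-5-[(tert-butyldiphenylsilyl)oxy]-2-oxo-3-[(2R)-2-[(triethylsilyl)oxy]pentadecyl]hepta-3,6-dienoate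
Product: 20 methyl (2S,3Z,5S)-5-[(tert-butyldiphenylsilyl)oxy]-2-hydroxy-3-[(2R)-2-[(triethylsilyl)oxy]pentadecyl]hepta-3,6-dienoate
Conditions: 2-methyl-CBS-oxazaborolidine (whichever enantiomer delivers the (2S)-carbinol), catecholborane, toluene/CH2Cl2, −78 °C
Reagents that add atoms: none
Why: Corey–Bakshi–Shibata reduction; the ketone should bind the catalyst boron anti to the branched alkenyl group, so with the appropriate catalyst enantiomer hydride is delivered to the face that gives the (2S)-carbinol (C6). Catecholborane at −78 °C reduces the activated ketone 1,2 under base-free conditions that leave the ester, the alkenes and the γ-hydrogen at C3 alone.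

Step 13
Reactants: 20 methyl (2S,3Z,5S)-5-[(tert-butyldiphenylsilyl)oxy]-2-hydroxy-3-[(2R)-2-[(triethylsilyl)oxy]pentadecyl]hepta-3,6-dienoate
Product: 21 methyl (2S,3Z,5S)-5-[(tert-butyldiphenylsilyl)oxy]-2-[(triethylsilyl)oxy]-3-[(2R)-2-[(triethylsilyl)oxy]pentadecyl]hepta-3,6-dienoate
Conditions: TESOTf, 2,6-lutidine, CH2Cl2, −78 °C
Reagents that add atoms: triethylsilyl trifluoromethanesulfonate, CC[Si](CC)(CC)OS(=O)(=O)C(F)(F)F
Why: Silylation of a hindered secondary alcohol with a silyl triflate and a non-nucleophilic base, which does not epimerise C6 or move the β,γ-double bond into conjugation.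

Step 14
Reactants: 21 methyl (2S,3Z,5S)-5-[(tert-butyldiphenylsilyl)oxy]-2-[(triethylsilyl)oxy]-3-[(2R)-2-[(triethylsilyl)oxy]pentadecyl]hepta-3,6-dienoate
Product: 22 tert-butyl{[(1R,4S)-3-methoxy-4-[(triethylsilyl)oxy]-5-[(2R)-2-[(triethylsilyl)oxy]pentadecyl]cyclohexa-2,5-dien-1-yl]oxy}diphenylsilane
Conditions: TiCl4, Zn, PbCl2 (cat.), TMEDA, CH3CHBr2, THF/CH2Cl2, 0 → 65 °C, high dilution
Reagents that add atoms: none
Why: The reagent made from TiCl4, Zn, catalytic PbCl2, TMEDA and CH3CHBr2 is a low-valent titanium ethylidene; it can exchange with the terminal vinyl group to put titanium on C4 (propene leaves), add [2+2] to the ester carbonyl at C5 and cyclorevert with loss of a titanium oxo species, or it can first ethylidenate the ester and then close the acyclic enol ether onto the vinyl group by olefin metathesis, and both paths end in 22. The closest known reactions are the titanium-alkylidene olefinic ester cyclisation to cyclic enol ethers under Takai–Utimoto conditions and the intramolecular trapping of a titanium alkylidene by an ester to give a carbocyclic enol ether; the difference here is that the alkoxy oxygen stays outside the new ring. The six-membered ring closes in the ring-closing-metathesis mode with the new C4=C5 bond endocyclic, and the Z-configured C1=C2 bond already holds C3 and C6 on the same side, so few rotors must be frozen. No stereocentre is formed, and C3, C6 and C2' are spectators. The step needs chemoselectivity between ring closure and simple ethylidenation: the single ester among silyl ethers fixes the site, high dilution and the templating Z-alkene favour closure, and the trisubstituted C1=C2 bond is too hindered to take part. C5 passes from ester to enol ether without being a ketone, so no enolisable dienone arises, and the amine-buffered medium holds no protic acid that could ionise the doubly allylic silyl ethers.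

Step 15
Reactants: 22 tert-butyl{[(1R,4S)-3-methoxy-4-[(triethylsilyl)oxy]-5-[(2R)-2-[(triethylsilyl)oxy]pentadecyl]cyclohexa-2,5-dien-1-yl]oxy}diphenylsilane
Product: 23 (1S,4R)-4-[(tert-butyldiphenylsilyl)oxy]-6-[(2R)-2-hydroxypentadecyl]-2-methoxycyclohexa-2,5-dien-1-ol
Conditions: HF·pyridine, excess pyridine, THF, 0 °C
Reagents that add atoms: none
Why: Fluoride cleavage of silyl ethers under pyridine buffering; secondary triethylsilyl ethers go far faster than the TBDPS ether, and the nearly neutral, water-free medium should spare the enol ether and the doubly allylic C–O bonds.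

Step 16
Reactants: 23 (1S,4R)-4-[(tert-butyldiphenylsilyl)oxy]-6-[(2R)-2-hydroxypentadecyl]-2-methoxycyclohexa-2,5-dien-1-ol
Product: 24 (1S,4R)-6-[(2R)-2-acetoxypentadecyl]-4-[(tert-butyldiphenylsilyl)oxy]-2-methoxycyclohexa-2,5-dien-1-yl acetate
Conditions: Ac2O, Et3N, DMAP (cat.), CH2Cl2, 0 °C → rt
Reagents that add atoms: acetic anhydride, CC(=O)OC(C)=O
Why: DMAP-catalysed acylation of both secondary hydroxyls under basic, acid-free conditions; no C–O bond at a stereocentre is broken.

Step 17
Reactants: 24 (1S,4R)-6-[(2R)-2-acetoxypentadecyl]-4-[(tert-butyldiphenylsilyl)oxy]-2-methoxycyclohexa-2,5-dien-1-yl acetate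
Product: 25 (1S,4R)-6-[(2R)-2-acetoxypentadecyl]-4-hydroxy-2-methoxycyclohexa-2,5-dien-1-yl acetate
Conditions: Bu4NF, AcOH (1:1), THF, 0 °C → rt
Reagents that add atoms: none
Why: Fluoride cleavage of the TBDPS ether; the acetic acid buffer keeps the liberated O3 protonated, so acetate cleavage, acetyl migration across the ring and base-induced aromatisation are suppressed.

## Compound list

1 | (trimethylsilyl)acetylene | C#C[Si](C)(C)C | starting material
2 | acrolein (prop-2-enal) | C=CC=O | starting material
3 | lithium (trimethylsilyl)acetylide | [Li]C#C[Si](C)(C)C | intermediate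
4 | rac-5-(trimethylsilyl)pent-1-en-4-yn-3-ol | C=CC(O)C#C[Si](C)(C)C | intermediate
5 | (3S)-5-(trimethylsilyl)pent-1-en-4-yn-3-ol | C=C[C@H](O)C#C[Si](C)(C)C | intermediate
6 | tert-butyl(diphenyl){[(3S)-5-(trimethylsilyl)pent-1-en-4-yn-3-yl]oxy}silane | C=C[C@H](O[Si](c1ccccc1)(c1ccccc1)C(C)(C)C)C#C[Si](C)(C)C | intermediate
7 | tert-butyl[(3S)-pent-1-en-4-yn-3-yloxy]diphenylsilane | C=C[C@H](O[Si](c1ccccc1)(c1ccccc1)C(C)(C)C)C#C | intermediate
8 | dodecylmagnesium bromide | CCCCCCCCCCCC[Mg]Br | starting material
9 | (R)-epichlorohydrin, (2R)-2-(chloromethyl)oxirane | ClC[C@H]1CO1 | starting material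
10 | (2R)-1-chloropentadecan-2-ol | ClC[C@H](O)CCCCCCCCCCCCC | intermediate
11 | (2R)-2-tridecyloxirane | CCCCCCCCCCCCC[C@@H]1CO1 | intermediate
12 | lithium acetylide of 7, [(3S)-3-[(tert-butyldiphenylsilyl)oxy]pent-4-en-1-yn-1-yl]lithium | [Li]C#C[C@@H](O[Si](c1ccccc1)(c1ccccc1)C(C)(C)C)C=C | intermediate
13 | (3S,7R)-3-[(tert-butyldiphenylsilyl)oxy]icos-1-en-4-yn-7-ol | CCCCCCCCCCCCC[C@@H](O)CC#C[C@@H](O[Si](c1ccccc1)(c1ccccc1)C(C)(C)C)C=C | intermediate
14 | (3S,4Z,7R)-3-[(tert-butyldiphenylsilyl)oxy]-5-(tributylstannyl)icosa-1,4-dien-7-ol | CCCCCCCCCCCCC[C@@H](O)C/C(=C/[C@@H](O[Si](c1ccccc1)(c1ccccc1)C(C)(C)C)C=C)[Sn](CCCC)(CCCC)CCCC | intermediate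
15 | tert-butyl{[(3S,4Z,7R)-7-[(triethylsilyl)oxy]-5-(tributylstannyl)icosa-1,4-dien-3-yl]oxy}diphenylsilane | CCCCCCCCCCCCC[C@@H](O[Si](CC)(CC)CC)C/C(=C/[C@@H](O[Si](c1ccccc1)(c1ccccc1)C(C)(C)C)C=C)[Sn](CCCC)(CCCC)CCCC | intermediate
16 | tert-butyl{[(3S,4Z,7R)-5-iodo-7-[(triethylsilyl)oxy]icosa-1,4-dien-3-yl]oxy}diphenylsilane | CCCCCCCCCCCCC[C@@H](O[Si](CC)(CC)CC)C/C(I)=C/[C@@H](O[Si](c1ccccc1)(c1ccccc1)C(C)(C)C)C=C | intermediate
17 | dimethyl oxalate | COC(=O)C(=O)OC | starting material
18 | alkenyllithium from 16 (lithium in place of iodine, alkene geometry retained), [(3S,7R)-3-[(tert-butyldiphenylsilyl)oxy]-7-[(triethylsilyl)oxy]icosa-1,4-dien-5-yl]lithium | CCCCCCCCCCCCC[C@@H](O[Si](CC)(CC)CC)C/C([Li])=C/[C@@H](O[Si](c1ccccc1)(c1ccccc1)C(C)(C)C)C=C | intermediate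
19 | methyl (3Z,5S)-5-[(tert-butyldiphenylsilyl)oxy]-2-oxo-3-[(2R)-2-[(triethylsilyl)oxy]pentadecyl]hepta-3,6-dienoate | CCCCCCCCCCCCC[C@@H](O[Si](CC)(CC)CC)C/C(=C/[C@@H](O[Si](c1ccccc1)(c1ccccc1)C(C)(C)C)C=C)C(=O)C(=O)OC | intermediate
20 | methyl (2S,3Z,5S)-5-[(tert-butyldiphenylsilyl)oxy]-2-hydroxy-3-[(2R)-2-[(triethylsilyl)oxy]pentadecyl]hepta-3,6-dienoate | CCCCCCCCCCCCC[C@@H](O[Si](CC)(CC)CC)C/C(=C/[C@@H](O[Si](c1ccccc1)(c1ccccc1)C(C)(C)C)C=C)[C@H](O)C(=O)OC | intermediate
21 | methyl (2S,3Z,5S)-5-[(tert-butyldiphenylsilyl)oxy]-2-[(triethylsilyl)oxy]-3-[(2R)-2-[(triethylsilyl)oxy]pentadecyl]hepta-3,6-dienoate | CCCCCCCCCCCCC[C@H](C/C(=C/[C@@H](O[Si](c1ccccc1)(c1ccccc1)C(C)(C)C)C=C)[C@H](O[Si](CC)(CC)CC)C(=O)OC)O[Si](CC)(CC)CC | intermediate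
22 | tert-butyl{[(1R,4S)-3-methoxy-4-[(triethylsilyl)oxy]-5-[(2R)-2-[(triethylsilyl)oxy]pentadecyl]cyclohexa-2,5-dien-1-yl]oxy}diphenylsilane | CCCCCCCCCCCCC[C@H](CC1=C[C@@H](O[Si](c2ccccc2)(c2ccccc2)C(C)(C)C)C=C(OC)[C@H]1O[Si](CC)(CC)CC)O[Si](CC)(CC)CC | intermediate
23 | (1S,4R)-4-[(tert-butyldiphenylsilyl)oxy]-6-[(2R)-2-hydroxypentadecyl]-2-methoxycyclohexa-2,5-dien-1-ol | CCCCCCCCCCCCC[C@@H](O)CC1=C[C@@H](O[Si](c2ccccc2)(c2ccccc2)C(C)(C)C)C=C(OC)[C@H]1O | intermediate
24 | (1S,4R)-6-[(2R)-2-acetoxypentadecyl]-4-[(tert-butyldiphenylsilyl)oxy]-2-methoxycyclohexa-2,5-dien-1-yl acetate | CCCCCCCCCCCCC[C@H](CC1=C[C@@H](O[Si](c2ccccc2)(c2ccccc2)C(C)(C)C)C=C(OC)[C@H]1OC(C)=O)OC(C)=O | intermediate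
25 | (1S,4R)-6-[(2R)-2-acetoxypentadecyl]-4-hydroxy-2-methoxycyclohexa-2,5-dien-1-yl acetate | CCCCCCCCCCCCC[C@H](CC1=C[C@@H](O)C=C(OC)[C@H]1OC(C)=O)OC(C)=O | target

## Step count and least certain steps

Total step count: 17. Longest linear sequence: 15 steps (steps 1–4 and 7–17); the epoxide branch (steps 5 and 6) joins at step 7.

**Step 14 (key step).** What may go wrong:
- alkylidenation of the ester without ring closure;
- reductive cleavage of the α-silyloxy C–O bond or of an allylic C–O bond by low-valent titanium;
- Lewis-acid-induced loss of a doubly allylic silyloxy group followed by aromatisation.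

Fallback, from 21 back to 22: the two events are separated and the ring is closed by a different metal. Ester 21 is methylenated with Cp2TiMe2 (toluene, 65 °C, dark) to the acyclic methyl enol ether (3S,4Z,6S)-6-[(tert-butyldiphenylsilyl)oxy]-2-methoxy-3-[(triethylsilyl)oxy]-4-[(2R)-2-[(triethylsilyl)oxy]pentadecyl]octa-1,4,7-triene F1. F1 is then closed to 22 by catalytic ring-closing metathesis with Mo(=CHCMe2Ph)(=N-2,6-iPr2C6H3)[OCMe(CF3)2]2 in benzene, or with the second-generation Grubbs catalyst RuCl2(=CHPh)(PCy3)(H2IMes), with loss of ethylene.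

**Step 12.** What may go wrong: poor facial selectivity, because the ester and the twisted, branched alkenyl group may not differ clearly in size for the catalyst; and competing conjugate reduction.

Fallback, from 19 back to 20: face selection is replaced by separation and stereoinversion. Luche reduction of 19 (NaBH4, CeCl3·7H2O, MeOH, −78 °C) gives 20 together with its C6 epimer, methyl (2R,3Z,5S)-5-[(tert-butyldiphenylsilyl)oxy]-2-hydroxy-3-[(2R)-2-[(triethylsilyl)oxy]pentadecyl]hepta-3,6-dienoate F2. C3 and C6 sit close together on the Z-alkene, so chromatographic separation is realistic. F2 is inverted under Mitsunobu conditions (PPh3, diisopropyl azodicarboxylate, 4-nitrobenzoic acid) to the (2S)-ester, methyl (2S,3Z,5S)-5-[(tert-butyldiphenylsilyl)oxy]-2-[(4-nitrobenzoyl)oxy]-3-[(2R)-2-[(triethylsilyl)oxy]pentadecyl]hepta-3,6-dienoate F3. Brief methanolysis (catalytic K2CO3, MeOH, 0 °C) converts F3 to 20.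

**Step 8.** What may go wrong: erosion of regioselectivity, because the directing hydroxyl is homopropargylic and not propargylic, so part of the tin is delivered to C2; and sluggish addition next to the bulky silyl ether.

Fallback, from 5 (with 11) back to 16: the hydrometallation is directed by a free propargylic O3–H instead.
- 5 is protected with 4-methoxybenzyl trichloroacetimidate and catalytic acid as 1-methoxy-4-({[(3S)-5-(trimethylsilyl)pent-1-en-4-yn-3-yl]oxy}methyl)benzene F4.
- C-desilylation (K2CO3, MeOH) gives 1-methoxy-4-{[(3S)-pent-1-en-4-yn-3-yloxy]methyl}benzene F5.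
- Its lithium acetylide opens 11 (BF3·OEt2, −78 °C) to (3S,7R)-3-[(4-methoxybenzyl)oxy]icos-1-en-4-yn-7-ol F6.
- Silylation gives triethyl{[(3S,7R)-3-[(4-methoxybenzyl)oxy]icos-1-en-4-yn-7-yl]oxy}silane F7.
- Buffered DDQ frees the propargylic alcohol (3S,7R)-7-[(triethylsilyl)oxy]icos-1-en-4-yn-3-ol F8.
- Hydroxyl-directed trans-hydroalumination with NaAlH2(OCH2CH2OCH3)2 (THF, 0 °C) and an iodine quench at −78 °C give (3S,4Z,7R)-5-iodo-7-[(triethylsilyl)oxy]icosa-1,4-dien-3-ol F9.
- TBDPSCl and imidazole convert F9 to 16.

**Step 11.** What may go wrong: migration of a silyl group from O3 or O2' to the carbanionic carbon (1,4-shift), double addition to the oxalate, or γ-deprotonation of the product by unreacted organolithium.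

Fallback, from 16 back to 19: a Nozaki–Hiyama–Kishi addition of 16 to methyl glyoxylate (CrCl2, catalytic NiCl2, DMSO, rt; divalent chromium, divalent nickel) tolerates the silyl ethers. It gives the hydroxy ester as a mixture of C6 epimers, methyl (2RS,3Z,5S)-5-[(tert-butyldiphenylsilyl)oxy]-2-hydroxy-3-[(2R)-2-[(triethylsilyl)oxy]pentadecyl]hepta-3,6-dienoate F10. Dess–Martin periodinane (NaHCO3, CH2Cl2) oxidises F10 to 19.

**Step 15.** What may go wrong: hydrolysis of the enol ether or ionisation at C3 or C6 under the slightly acidic fluoride source, and partial loss of the TBDPS group on longer exposure.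

Fallback, from 22 back to 24: the free diol is bypassed by a direct silyl-to-acetyl exchange. Acetic anhydride with catalytic Bu4NF in THF exchanges the two triethylsilyl ethers for acetates under non-acidic conditions, while the TBDPS ether is too hindered to react. This gives 24 in one operation with no new intermediate.

## Further compounds

F1 | step 14 | (3S,4Z,6S)-6-[(tert-butyldiphenylsilyl)oxy]-2-methoxy-3-[(triethylsilyl)oxy]-4-[(2R)-2-[(triethylsilyl)oxy]pentadecyl]octa-1,4,7-triene | CCCCCCCCCCCCC[C@H](C/C(=C/[C@@H](O[Si](c1ccccc1)(c1ccccc1)C(C)(C)C)C=C)[C@H](O[Si](CC)(CC)CC)C(=C)OC)O[Si](CC)(CC)CC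
F2 | step 12 | methyl (2R,3Z,5S)-5-[(tert-butyldiphenylsilyl)oxy]-2-hydroxy-3-[(2R)-2-[(triethylsilyl)oxy]pentadecyl]hepta-3,6-dienoate | CCCCCCCCCCCCC[C@@H](O[Si](CC)(CC)CC)C/C(=C/[C@@H](O[Si](c1ccccc1)(c1ccccc1)C(C)(C)C)C=C)[C@@H](O)C(=O)OC
F3 | step 12 | methyl (2S,3Z,5S)-5-[(tert-butyldiphenylsilyl)oxy]-2-[(4-nitrobenzoyl)oxy]-3-[(2R)-2-[(triethylsilyl)oxy]pentadecyl]hepta-3,6-dienoate | CCCCCCCCCCCCC[C@@H](O[Si](CC)(CC)CC)C/C(=C/[C@@H](O[Si](c1ccccc1)(c1ccccc1)C(C)(C)C)C=C)[C@H](OC(=O)c1ccc(cc1)[N+](=O)[O-])C(=O)OC
F4 | step 8 | 1-methoxy-4-({[(3S)-5-(trimethylsilyl)pent-1-en-4-yn-3-yl]oxy}methyl)benzene | C=C[C@H](OCc1ccc(OC)cc1)C#C[Si](C)(C)C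
F5 | step 8 | 1-methoxy-4-{[(3S)-pent-1-en-4-yn-3-yloxy]methyl}benzene | C=C[C@H](OCc1ccc(OC)cc1)C#C
F6 | step 8 | (3S,7R)-3-[(4-methoxybenzyl)oxy]icos-1-en-4-yn-7-ol | CCCCCCCCCCCCC[C@@H](O)CC#C[C@@H](OCc1ccc(OC)cc1)C=C
F7 | step 8 | triethyl{[(3S,7R)-3-[(4-methoxybenzyl)oxy]icos-1-en-4-yn-7-yl]oxy}silane | CCCCCCCCCCCCC[C@@H](O[Si](CC)(CC)CC)CC#C[C@@H](OCc1ccc(OC)cc1)C=C
F8 | step 8 | (3S,7R)-7-[(triethylsilyl)oxy]icos-1-en-4-yn-3-ol | CCCCCCCCCCCCC[C@@H](O[Si](CC)(CC)CC)CC#C[C@@H](O)C=C
F9 | step 8 | (3S,4Z,7R)-5-iodo-7-[(triethylsilyl)oxy]icosa-1,4-dien-3-ol | CCCCCCCCCCCCC[C@@H](O[Si](CC)(CC)CC)C/C(I)=C/[C@@H](O)C=C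
F10 | step 11 | methyl (2RS,3Z,5S)-5-[(tert-butyldiphenylsilyl)oxy]-2-hydroxy-3-[(2R)-2-[(triethylsilyl)oxy]pentadecyl]hepta-3,6-dienoate (C2 epimer mixture) | CCCCCCCCCCCCC[C@@H](O[Si](CC)(CC)CC)C/C(=C/[C@@H](O[Si](c1ccccc1)(c1ccccc1)C(C)(C)C)C=C)C(O)C(=O)OC
F0 | step 15 | none | none
A1 | alternative 1 | silicon-tethered dienyne: diisopropylsilylene bis-ether of (4R)-heptadec-1-yn-4-ol and (1Z,3E)-4-[(tert-butyldiphenylsilyl)oxy]-2-methoxybuta-1,3-dien-1-ol | CCCCCCCCCCCCC[C@H](CC#C)O[Si](C(C)C)(C(C)C)O/C=C(OC)/C=C/O[Si](c1ccccc1)(c1ccccc1)C(C)(C)C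
A2 | alternative 1 | bicyclic diisopropylsilaketal (O6–Si–O2') of the O3-TBDPS-protected methoxycyclohexadiene | CCCCCCCCCCCCC[C@H](CC1=C[C@@H](O[Si](c2ccccc2)(c2ccccc2)C(C)(C)C)C=C(OC)[C@H]1O3)O[Si]3(C(C)C)C(C)C
A3 | alternative 2 | (1E,3E)-4-[(tert-butyldimethylsilyl)oxy]-3-[(2R)-2-[(tert-butyldimethylsilyl)oxy]pentadecyl]buta-1,3-dien-1-yl acetate | CCCCCCCCCCCCC[C@H](CC(=C\O[Si](C)(C)C(C)(C)C)/C=C/OC(C)=O)O[Si](C)(C)C(C)(C)C
A4 | alternative 2 | (2S)-2-tert-butyl-5-methylidene-1,3-dioxolan-4-one | C=C1O[C@H](C(C)(C)C)OC1=O
A5 | alternative 2 | spiro dioxolanone cyclohexene adduct | CCCCCCCCCCCCC[C@H](CC1=C[C@@H](OC(C)=O)C[C@@]2(O[C@H](C(C)(C)C)OC2=O)[C@H]1O[Si](C)(C)C(C)(C)C)O[Si](C)(C)C(C)(C)C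
A6 | alternative 3 | (2E,4S,5Z,8R)-4-[(tert-butyldimethylsilyl)oxy]-6-iodo-2-methoxy-8-[(triethylsilyl)oxy]henicosa-2,5-dienal | CCCCCCCCCCCCC[C@H](C/C(I)=C/[C@@H](O[Si](C)(C)C(C)(C)C)/C=C(/OC)C=O)O[Si](CC)(CC)CC
A7 | alternative 3 | cyclised dienol with free C6 hydroxyl, O3-TBS and O2'-TES | CCCCCCCCCCCCC[C@H](CC1=C[C@@H](O[Si](C)(C)C(C)(C)C)C=C(OC)[C@H]1O)O[Si](CC)(CC)CC
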